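Everything rests on closing ring C of the upper (epioritin) unit last, between the ring A phenolic oxygen O1 (on C8a) and the benzylic carbon C2 that carries ring B. An intramolecular Mitsunobu etherification of an anti-1,2-diol inverts C2 and so delivers in one operation the 2,3-cis-3,4-trans ring C, which equilibrating closures disfavour; it exploits the acidity of the C8a phenol and the benzylic position of C2. The precursor is an open-chain 1,3,3-triarylpropane-1,2-diol, unravelled from a daphnetin-derived lactone, a temporary ring that sets C4 by conjugate arylation with the lower-unit boronate and C3 by enolate hydroxylation. The lower flavan-3,4-diol comes from a chalcone epoxide.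

Key step: step 15

Remark: the target is read as epioritin-(4β→6)-oritin-4α-ol, upper unit (rings A, B, C) 2R,3R,4S and lower unit (rings D, E, F) 2R,3S,4R. In protected intermediates some CIP descriptors change through the priority rules only, and the SMILES is decisive. ArD stands for the lower-unit group (2R,3R,4R)-7,8-bis(benzyloxy)-2-[4-(benzyloxy)phenyl]-3,4-bis[(benzyloxy)methoxy]chroman-6-yl (2,3-trans-3,4-trans, as in 11).

Step 1
Reactants: 1 1-(2,3,4-trihydroxyphenyl)ethanone
Product: 2 1-[3,4-bis(benzyloxy)-2-hydroxyphenyl]ethanone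
Conditions: BnBr (2.1 equiv), K2CO3, acetone, reflux
Reagents that add atoms: benzyl bromide, BrCc1ccccc1
Why: Williamson etherification; the 2-hydroxyl is held in a hydrogen bond to the acetyl carbonyl and should stay free, so only the 3- and 4-hydroxyls are benzylated.

Step 2
Reactants: 2 1-[3,4-bis(benzyloxy)-2-hydroxyphenyl]ethanone
Product: 3 1-[3,4-bis(benzyloxy)-5-bromo-2-hydroxyphenyl]ethanone
Conditions: NBS, MeCN, 0 °C → rt
Reagents that add atoms: N-bromosuccinimide, O=C1CCC(=O)N1Br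
Why: Electrophilic aromatic bromination should go para to the free phenol and ortho to the 4-benzyloxy group (C5), the only position activated by two oxygen donors; this carbon becomes C6 of ring D.

Step 3
Reactants: 3 1-[3,4-bis(benzyloxy)-5-bromo-2-hydroxyphenyl]ethanone
Product: 4 1-[3,4-bis(benzyloxy)-5-bromo-2-(methoxymethoxy)phenyl]ethanone
Conditions: NaH, MOMCl, DMF, 0 °C → rt
Reagents that add atoms: chloromethyl methyl ether, COCCl
Why: O-alkylation of the sodium phenoxide masks the chelated phenol as a MOM ether, so that the later nucleophilic epoxidation of the enone is not diverted into Algar–Flynn–Oyamada chemistry.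

Step 4
Reactants: 4 1-[3,4-bis(benzyloxy)-5-bromo-2-(methoxymethoxy)phenyl]ethanone; 5 4-(benzyloxy)benzaldehyde
Product: 6 (E)-1-[3,4-bis(benzyloxy)-5-bromo-2-(methoxymethoxy)phenyl]-3-[4-(benzyloxy)phenyl]prop-2-en-1-one
Conditions: KOH (aq.), EtOH/THF, rt
Reagents that add atoms: none
Why: Claisen–Schmidt condensation of a methyl ketone with a non-enolisable aldehyde gives the (E)-chalcone under thermodynamic control.

Step 5
Reactants: 6 (E)-chalcone
Product: 7 [(2R,3S)-3-[4-(benzyloxy)phenyl]oxiran-2-yl][3,4-bis(benzyloxy)-5-bromo-2-(methoxymethoxy)phenyl]methanone (trans-epoxide)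
Conditions: poly-L-leucine, urea–H2O2, DBU, THF, rt
Reagents that add atoms: urea–hydrogen peroxide, NC(N)=O.OO
Why: Juliá–Colonna epoxidation: hydroperoxide adds to the enone held by the helical poly-L-leucine, which should give the trans (αR,βS)-epoxy ketone and thereby fix the absolute configuration of the lower unit.

Step 6
Reactants: 7 MOM-protected epoxy ketone
Product: 9 (2R,3R)-7,8-bis(benzyloxy)-2-[4-(benzyloxy)phenyl]-6-bromo-3-hydroxy-2,3-dihydro-4H-chromen-4-one (2,3-trans dihydroflavonol), via phenolic epoxy ketone 8 (not isolated)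
Conditions: HCl (cat.), MeOH/THF, 45 °C
Reagents that add atoms: none
Why: Acidic methanolysis of the MOM acetal frees the phenol, which opens the epoxide at the benzylic carbon in a 6-endo closure with inversion (oxirane C3 S becomes C2 R) while the carbinol carbon is untouched, giving the 2,3-trans dihydroflavonol.

Step 7
Reactants: 9 (2R,3R)-dihydroflavonol
Product: 10 (2R,3S,4R)-7,8-bis(benzyloxy)-2-[4-(benzyloxy)phenyl]-6-bromochromane-3,4-diol (2,3-trans-3,4-trans)
Conditions: NaBH4, MeOH/THF, 0 °C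
Reagents that add atoms: none
Why: Carbonyl reduction; hydride should add axially to C4 of the half-chair that carries equatorial 2-aryl and 3-hydroxyl groups, giving the equatorial 4-alcohol trans to the 3-hydroxyl.

Step 8
Reactants: 10 (2R,3S,4R)-flavan-3,4-diol
Product: 11 (2R,3R,4R)-7,8-bis(benzyloxy)-2-[4-(benzyloxy)phenyl]-3,4-bis[(benzyloxy)methoxy]-6-bromochromane (bis-BOM ether of 10; spatial arrangement unchanged)
Conditions: BnOCH2Cl, iPr2NEt, tetrabutylammonium iodide (cat.), ClCH2CH2Cl, 50 °C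
Reagents that add atoms: benzyl chloromethyl ether, ClCOCc1ccccc1
Why: Base-mediated O-alkylation of both secondary alcohols with a reactive α-chloro ether; BOM acetals are stable to base, organometallics and hydride and leave later by hydrogenolysis with the benzyl ethers, so the benzylic C4–O bond never meets acid.

Step 9
Reactants: 11 aryl bromide
Product: 12 2-{(2R,3R,4R)-7,8-bis(benzyloxy)-2-[4-(benzyloxy)phenyl]-3,4-bis[(benzyloxy)methoxy]chroman-6-yl}-4,4,5,5-tetramethyl-1,3,2-dioxaborolane (ArD–Bpin)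
Conditions: B2pin2, PdCl2(dppf) (cat.), KOAc, dioxane, 90 °C
Reagents that add atoms: bis(pinacolato)diboron, CC1(C)OB(OC1(C)C)B1OC(C)(C)C(C)(C)O1
Why: Miyaura borylation (oxidative addition, acetate-assisted transmetallation with the diboron, reductive elimination) tolerates all the ether groups.

Step 10
Reactants: 13 7,8-dihydroxy-2H-chromen-2-one (daphnetin)
Product: 14 7,8-bis(benzyloxy)-2H-chromen-2-one
Conditions: BnBr, K2CO3, DMF, 60 °C
Reagents that add atoms: benzyl bromide, BrCc1ccccc1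
Why: Williamson etherification of both phenols; the lactone is inert to carbonate.

Step 11
Reactants: 12 ArD–Bpin; 14 7,8-bis(benzyloxy)-2H-chromen-2-one (in excess)
Product: 15 (4R)-4-ArD-7,8-bis(benzyloxy)-3,4-dihydro-2H-chromen-2-one (ArD on the face that becomes 4β of the upper unit)
Conditions: Rh(acac)(C2H4)2 (cat.), (S)-SEGPHOS, KOH (cat.), dioxane/H2O 10:1, 60 °C
Reagents that add atoms: none
Why: Hayashi–Miyaura reaction: the aryl–rhodium species adds across C3=C4 of the coumarin and water protonates the oxa-π-allyl rhodium; the chiral bisphosphine selects the coumarin face and so sets C4, the (S)-ligand being chosen because the (R)-ligand is the one known to give (R)-4-arylchroman-2-ones from simple coumarins and the opposite face is needed here.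

Step 12
Reactants: 15 (4R)-4-aryl lactone
Product: 16 (3R,4R)-4-ArD-7,8-bis(benzyloxy)-3-hydroxy-3,4-dihydro-2H-chromen-2-one (3,4-trans)
Conditions: NaN(SiMe3)2, THF, −78 °C; 3-phenyl-2-(phenylsulfonyl)oxaziridine; AcOH quench
Reagents that add atoms: 3-phenyl-2-(phenylsulfonyl)oxaziridine, O=S(=O)(c1ccccc1)N1OC1c1ccccc1
Why: Davis enolate hydroxylation: the sodium enolate of the lactone should be oxidised on the face opposite to the C4 aryl group, so the temporary ring sets C3 trans to C4.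

Step 13
Reactants: 16 (3R,4R)-hydroxy lactone; 17 [4-(benzyloxy)phenyl]magnesium bromide
Product: 19 (2R,3R)-3-ArD-3-[3,4-bis(benzyloxy)-2-hydroxyphenyl]-1-[4-(benzyloxy)phenyl]-2-hydroxypropan-1-one, via Weinreb amide 18 (not isolated)
Conditions: MeNH(OMe)·HCl, iPrMgCl, THF, −20 → 0 °C; then 17, 0 °C → rt; aq. NH4Cl
Reagents that add atoms: N,O-dimethylhydroxylamine hydrochloride, CNOC.Cl (its atoms enter 18 and leave again before 19)
Why: One-pot Weinreb ketone synthesis: the chloromagnesium amide opens the aryl lactone to the N-methoxy-N-methylamide, whose magnesium chelate with the aryl Grignard reagent survives until work-up and so stops at the ketone, while C3 is shielded from epimerisation as its alkoxide.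

Step 14
Reactants: 19 (2R,3R)-α-hydroxy ketone
Product: 20 (1S,2R,3R)-3-ArD-3-[3,4-bis(benzyloxy)-2-hydroxyphenyl]-1-[4-(benzyloxy)phenyl]propane-1,2-diol (1,2-anti)
Conditions: Zn(BH4)2, Et2O/THF, −20 → 0 °C; aq. NH4Cl
Reagents that add atoms: none
Why: Chelation-controlled (Cram chelate) reduction: zinc bridges the carbonyl and the α-oxygen and hydride is delivered anti to the diarylmethyl substituent, which should give the 1,2-anti diol with the (1S)-carbinol.

Step 15
Reactants: 20 (1S,2R,3R)-anti-diol phenol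
Product: 21 (2R,3R,4R)-4-ArD-7,8-bis(benzyloxy)-2-[4-(benzyloxy)phenyl]chroman-3-ol (upper unit 2,3-cis-3,4-trans)
Conditions: PPh3, DIAD, THF, 0 °C → rt
Reagents that add atoms: none
Why: Mitsunobu etherification: the phosphine–azodicarboxylate betaine deprotonates the ring A phenol (C8a–OH, the most acidic hydroxyl), the benzylic C2 hydroxyl becomes an alkoxyphosphonium ion, and phenoxide O1 displaces triphenylphosphine oxide from C2 in an SN2 step. The closest known reaction type is the Mitsunobu cyclisation of 1-aryl-3-(2-hydroxyaryl)propane-1,2-diols to flavan-3-ols. Ring C is closed in the 6-exo-tet mode. The only new stereocentre is C2, controlled by inversion of the (1S)-carbinol set in step 14, so that ring B ends cis to the C3 hydroxyl (2R), while C3 and C4 are not touched. The step needs activation of the benzylic hydroxyl in preference to the C3 hydroxyl, O-alkylation of the phenol in preference to epoxide formation, and SN2 in preference to ionisation at the p-alkoxybenzylic carbon. These should be secured by the shielding of the C3 hydroxyl by the diarylmethyl group, by the low pKa of the phenol together with the six-membered transition state, and by the non-ionising solvent at low temperature.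

Step 16
Reactants: 21 protected dimer
Product: 22 (2R,3R,4S)-2-(4-hydroxyphenyl)-4-[(2R,3S,4R)-3,4,7,8-tetrahydroxy-2-(4-hydroxyphenyl)chroman-6-yl]chromane-3,7,8-triol (CNP0391561.5)
Conditions: H2 (1 atm), Pd(OH)2/C, THF/MeOH, rt
Reagents that add atoms: none
Why: Hydrogenolysis cleaves the six benzyl ethers and the two BOM groups (the hemiacetals so formed lose formaldehyde) under neutral conditions, in which the C2–O1 bonds and the hydroxyl-flanked benzylic C4–OH of the lower unit should be retained.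

Compound list
1 | 1-(2,3,4-trihydroxyphenyl)ethanone (gallacetophenone) | CC(=O)c1ccc(O)c(O)c1O | starting material
2 | 1-[3,4-bis(benzyloxy)-2-hydroxyphenyl]ethanone | CC(=O)c1ccc(OCc2ccccc2)c(OCc2ccccc2)c1O | intermediate
3 | 1-[3,4-bis(benzyloxy)-5-bromo-2-hydroxyphenyl]ethanone | CC(=O)c1cc(Br)c(OCc2ccccc2)c(OCc2ccccc2)c1O | intermediate
4 | 1-[3,4-bis(benzyloxy)-5-bromo-2-(methoxymethoxy)phenyl]ethanone | CC(=O)c1cc(Br)c(OCc2ccccc2)c(OCc2ccccc2)c1OCOC | intermediate
5 | 4-(benzyloxy)benzaldehyde | O=Cc1ccc(OCc2ccccc2)cc1 | starting material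
6 | (E)-1-[3,4-bis(benzyloxy)-5-bromo-2-(methoxymethoxy)phenyl]-3-[4-(benzyloxy)phenyl]prop-2-en-1-one | O=C(/C=C/c1ccc(OCc2ccccc2)cc1)c1cc(Br)c(OCc2ccccc2)c(OCc2ccccc2)c1OCOC | intermediate
7 | [(2R,3S)-3-[4-(benzyloxy)phenyl]oxiran-2-yl][3,4-bis(benzyloxy)-5-bromo-2-(methoxymethoxy)phenyl]methanone | O=C([C@@H]1O[C@H]1c1ccc(OCc2ccccc2)cc1)c1cc(Br)c(OCc2ccccc2)c(OCc2ccccc2)c1OCOC | intermediate
8 | [(2R,3S)-3-[4-(benzyloxy)phenyl]oxiran-2-yl][3,4-bis(benzyloxy)-5-bromo-2-hydroxyphenyl]methanone | O=C([C@@H]1O[C@H]1c1ccc(OCc2ccccc2)cc1)c1cc(Br)c(OCc2ccccc2)c(OCc2ccccc2)c1O | intermediate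
9 | (2R,3R)-7,8-bis(benzyloxy)-2-[4-(benzyloxy)phenyl]-6-bromo-3-hydroxy-2,3-dihydro-4H-chromen-4-one | O=C1[C@H](O)[C@@H](c2ccc(OCc3ccccc3)cc2)Oc2c(OCc3ccccc3)c(OCc3ccccc3)c(Br)cc21 | intermediate
10 | (2R,3S,4R)-7,8-bis(benzyloxy)-2-[4-(benzyloxy)phenyl]-6-bromochromane-3,4-diol | Brc1cc2c(c(OCc3ccccc3)c1OCc1ccccc1)O[C@H](c1ccc(OCc3ccccc3)cc1)[C@@H](O)[C@@H]2O | intermediate
11 | (2R,3R,4R)-7,8-bis(benzyloxy)-2-[4-(benzyloxy)phenyl]-3,4-bis[(benzyloxy)methoxy]-6-bromochromane | Brc1cc2c(c(OCc3ccccc3)c1OCc1ccccc1)O[C@H](c1ccc(OCc3ccccc3)cc1)[C@@H](OCOCc1ccccc1)[C@@H]2OCOCc1ccccc1 | intermediate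
12 | 2-{(2R,3R,4R)-7,8-bis(benzyloxy)-2-[4-(benzyloxy)phenyl]-3,4-bis[(benzyloxy)methoxy]chroman-6-yl}-4,4,5,5-tetramethyl-1,3,2-dioxaborolane | CC1(C)OB(OC1(C)C)c1cc2c(c(OCc3ccccc3)c1OCc1ccccc1)O[C@H](c1ccc(OCc3ccccc3)cc1)[C@@H](OCOCc1ccccc1)[C@@H]2OCOCc1ccccc1 | intermediate
13 | 7,8-dihydroxy-2H-chromen-2-one (daphnetin) | O=c1ccc2ccc(O)c(O)c2o1 | starting material
14 | 7,8-bis(benzyloxy)-2H-chromen-2-one | O=c1ccc2ccc(OCc3ccccc3)c(OCc3ccccc3)c2o1 | intermediate
15 | (4R)-4-ArD-7,8-bis(benzyloxy)-3,4-dihydro-2H-chromen-2-one | O=C1C[C@@H](c2cc3c(c(OCc4ccccc4)c2OCc2ccccc2)O[C@H](c2ccc(OCc4ccccc4)cc2)[C@@H](OCOCc2ccccc2)[C@@H]3OCOCc2ccccc2)c2ccc(OCc3ccccc3)c(OCc3ccccc3)c2O1 | intermediate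
16 | (3R,4R)-4-ArD-7,8-bis(benzyloxy)-3-hydroxy-3,4-dihydro-2H-chromen-2-one (3,4-trans) | O=C1[C@H](O)[C@@H](c2cc3c(c(OCc4ccccc4)c2OCc2ccccc2)O[C@H](c2ccc(OCc4ccccc4)cc2)[C@@H](OCOCc2ccccc2)[C@@H]3OCOCc2ccccc2)c2ccc(OCc3ccccc3)c(OCc3ccccc3)c2O1 | intermediate
17 | [4-(benzyloxy)phenyl]magnesium bromide | Br[Mg]c1ccc(OCc2ccccc2)cc1 | starting material
18 | (2R,3R)-3-ArD-3-[3,4-bis(benzyloxy)-2-hydroxyphenyl]-2-hydroxy-N-methoxy-N-methylpropanamide | CON(C)C(=O)[C@H](O)[C@@H](c1cc2c(c(OCc3ccccc3)c1OCc1ccccc1)O[C@H](c1ccc(OCc3ccccc3)cc1)[C@@H](OCOCc1ccccc1)[C@@H]2OCOCc1ccccc1)c1ccc(OCc2ccccc2)c(OCc2ccccc2)c1O | intermediate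
19 | (2R,3R)-3-ArD-3-[3,4-bis(benzyloxy)-2-hydroxyphenyl]-1-[4-(benzyloxy)phenyl]-2-hydroxypropan-1-one | O=C(c1ccc(OCc2ccccc2)cc1)[C@H](O)[C@@H](c1cc2c(c(OCc3ccccc3)c1OCc1ccccc1)O[C@H](c1ccc(OCc3ccccc3)cc1)[C@@H](OCOCc1ccccc1)[C@@H]2OCOCc1ccccc1)c1ccc(OCc2ccccc2)c(OCc2ccccc2)c1O | intermediate
20 | (1S,2R,3R)-3-ArD-3-[3,4-bis(benzyloxy)-2-hydroxyphenyl]-1-[4-(benzyloxy)phenyl]propane-1,2-diol (1,2-anti) | O[C@@H](c1ccc(OCc2ccccc2)cc1)[C@H](O)[C@@H](c1cc2c(c(OCc3ccccc3)c1OCc1ccccc1)O[C@H](c1ccc(OCc3ccccc3)cc1)[C@@H](OCOCc1ccccc1)[C@@H]2OCOCc1ccccc1)c1ccc(OCc2ccccc2)c(OCc2ccccc2)c1O | intermediate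
21 | (2R,3R,4R)-4-ArD-7,8-bis(benzyloxy)-2-[4-(benzyloxy)phenyl]chroman-3-ol (upper unit 2,3-cis-3,4-trans) | c1ccccc1COc1ccc([C@H]2Oc3c(ccc(OCc4ccccc4)c3OCc3ccccc3)[C@H](c3cc4c(c(OCc5ccccc5)c3OCc3ccccc3)O[C@H](c3ccc(OCc5ccccc5)cc3)[C@@H](OCOCc3ccccc3)[C@@H]4OCOCc3ccccc3)[C@H]2O)cc1 | intermediate
22 | (2R,3R,4S)-2-(4-hydroxyphenyl)-4-[(2R,3S,4R)-3,4,7,8-tetrahydroxy-2-(4-hydroxyphenyl)chroman-6-yl]chromane-3,7,8-triol | Oc1ccc([C@H]2Oc3c(ccc(O)c3O)[C@H](c3cc4c(c(O)c3O)O[C@H](c3ccc(O)cc3)[C@@H](O)[C@@H]4O)[C@H]2O)cc1 | target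

Total step count: 16. Longest linear sequence: 15 steps (steps 1–9, then 11–16); step 10 is a one-step side branch.

Steps most likely to fail

Step 11. Insertion of the electron-rich 7-alkoxycoumarin into the aryl–rhodium bond may be slow, so that the hindered ortho-alkoxy arylboronate is lost by protodeboronation, and facial control may erode. The fallback separates bond formation from stereocontrol and sets out from 12 and 14. An oxidative boron-Heck coupling (Pd(OAc)2, 1,10-phenanthroline, O2, DMF) should give the flat 4-ArD-7,8-bis(benzyloxy)-2H-chromen-2-one F1. Asymmetric conjugate reduction of F1 with copper hydride (Cu(OAc)2, DTBM-SEGPHOS of the enantiomer that delivers hydride to the required face, diethoxymethylsilane, t-BuOH, toluene) then comes back to the route at 15.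

Step 15. The p-alkoxybenzylic alkoxyphosphonium ion may ionise before displacement, with loss of the inversion, or the C3 hydroxyl may close an epoxide. The fallback sets out from 20 and uses acyloxonium instead of phosphonium activation. HC(OEt)3 with PPTS in ClCH2CH2Cl (rt → 60 °C) forms the 1,2-cyclic orthoformate, whose dioxolan-2-ylium ion should be opened at the benzylic carbon by the ring A phenol with inversion, giving (2R,3R,4R)-4-ArD-7,8-bis(benzyloxy)-2-[4-(benzyloxy)phenyl]chroman-3-yl formate F2. Methanolysis of F2 (K2CO3, MeOH) comes back to the route at 21.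

Step 6. The epoxide may ionise at the p-alkoxybenzylic carbon before or during MOM removal, which scrambles C2 or triggers an aryl or acyl shift. The fallback sets out from 7 and opens the epoxide with a soft nucleophile first. BnSH with SnCl4 (CH2Cl2, −20 °C) should open the oxirane at the benzylic carbon and remove the MOM group, giving (2S)-1-[3,4-bis(benzyloxy)-5-bromo-2-hydroxyphenyl]-3-[4-(benzyloxy)phenyl]-3-(benzylsulfanyl)-2-hydroxypropan-1-one F3 (both C3 epimers; the carbinol carbon keeps the configuration of 7). Thiophilic activation of F3 with AgBF4 (CH2Cl2, 0 °C) closes the pyranone ring and comes back to the route at 9.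

Further compounds
F1 | step 11 | 4-ArD-7,8-bis(benzyloxy)-2H-chromen-2-one | O=c1cc(c2cc3c(c(OCc4ccccc4)c2OCc2ccccc2)O[C@H](c2ccc(OCc4ccccc4)cc2)[C@@H](OCOCc2ccccc2)[C@@H]3OCOCc2ccccc2)c2ccc(OCc3ccccc3)c(OCc3ccccc3)c2o1
F2 | step 15 | (2R,3R,4R)-4-ArD-7,8-bis(benzyloxy)-2-[4-(benzyloxy)phenyl]chroman-3-yl formate | c1ccccc1COc1ccc([C@H]2Oc3c(ccc(OCc4ccccc4)c3OCc3ccccc3)[C@H](c3cc4c(c(OCc5ccccc5)c3OCc3ccccc3)O[C@H](c3ccc(OCc5ccccc5)cc3)[C@@H](OCOCc3ccccc3)[C@@H]4OCOCc3ccccc3)[C@H]2OC=O)cc1
F3 | step 6 | (2S)-1-[3,4-bis(benzyloxy)-5-bromo-2-hydroxyphenyl]-3-[4-(benzyloxy)phenyl]-3-(benzylsulfanyl)-2-hydroxypropan-1-one | O=C([C@H](O)C(SCc1ccccc1)c1ccc(OCc2ccccc2)cc1)c1cc(Br)c(OCc2ccccc2)c(OCc2ccccc2)c1O
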